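all flasks: pre-initiator 10 mol%

| flask | free monomer | remark | time |
|---|---|---|---|
| north | 0.025 M | run made earlier |  |
| north-west | 0.10 M | run made earlier |  |
| flask | 0.050 M |  | 4.0 min |

- north (time / min: monomer in chains / %, free monomer / %): 0.417: 2.0, 97.3; 0.667: 3.0, 96.6; 0.833: 2.0, 96.2; 1.33: 0.6, 98.7; 2.00: 0, 99.8; 3.00: 0.3, 98.7; 5.00: 0, 98.8
- north-west (time / min: monomer in chains / %, free monomer / %): 0.417: 14.3, 85.5; 0.667: 25.4, 74.8; 0.833: 31.3, 68.3; 1.33: 43.8, 55.5; 2.00: 52.7, 46.5; 3.00: 58.4, 40.5; 5.00: 61.9, 37.3

(each reading ± 0.5 percentage points)

1. whether the average number of monomer units in a chain (chains begun, living or dead) reaches 10 by 4.0 min (no / yes)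
2. average number of monomer units in a chain (chains begun, living or dead) at 4.0 min

- the average divides the monomer in chains by the number of chains begun, living and dead together
- the earlier runs do not show the number of chains; that part of a forecast is a guess

The north-west run, charged at 0.10 M, holds 37.3% of its free monomer at 5.00 min, and its loss has slowed by then, so that reading, with its scatter, is taken as an estimate of a floor M_e = 0.0373 M, the free monomer level at which net passage into chains stops, known as the equilibrium monomer concentration. The north run starts at 0.025 M, less than M_e, and shows 0% in chains at 5.00 min.

If net growth stops at M_e, the flask, charged at 0.050 M, has room for about 0.0127 M in chains. Turned round: the pre-initiator charge in the flask supplies 0.00500 M, and for the average to reach 10 by 4.0 min, that room must be shared among about 0.00127 M of chains or fewer, a quarter of that charge. The readings show no count of chains, so the count is a guess; my own reckoning takes one chain per pre-initiator, which gives an average of 2.54 and the answer no.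

The forecast says no and 3, on the ground that “most initiator probably starts chains”; its average stands above the one reckoned here.

The flask gives no, with an average of 2.45 at 4.0 min.

    free monomer + initiator → living end + monomer in chains (k = 1.09 M⁻¹ s⁻¹)
    monomer in chains + living end → free monomer + living end, rate k2*[living end] as long as [monomer in chains] is above zero (k = 0.0700 s⁻¹)
    free monomer + initiator → spent initiator (k = 0.101 M⁻¹ s⁻¹)
    free monomer + living end → monomer in chains + living end, rate k4*[living end]*[free monomer] (k = 1.88 M⁻¹ s⁻¹)
    pre-initiator → initiator (k = 0.0907 s⁻¹)

At 4.00 min the flask holds a living end of 0.00458 M, nearly all of the pre-initiator charge. The neighbour charged at 0.20 M of free monomer, with the same loading and time, has room above M_e for 81.3% of its charge; at 4.00 min it holds 80.5% in chains, with an average of 8.80.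

The numbers in the tables are calculated for substances that don't exist, and the scatter is random.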